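**Assumption:** the target has no stereocentre, so there is no configuration to set; the acyl chain is read as C23 (23 carbons including C=O, C30H52O2), and compounds 1 and 2 are bought.

**Retrosynthetic overview**
1. The target is cut once, at C3–C4 of the acyl chain, into a C3 ester piece and a C20 piece: benzyl 3-bromopropanoate 1 and 1-bromoicosane 2.
2. Both carbons to be joined are electrophilic (the β-carbon of an ester and a primary bromide carbon), so 1 is polarity-inverted by zinc insertion to the zinc homoenolate 3, a d3 reagent.
3. Pd-catalysed alkyl–alkyl coupling of 3 with 2 in the same flask gives the target 4.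
4. No ring is formed: the phenyl ring and the ester C–O bond arrive ready-made in 1.

**Route**

Step 1
Reactants: 1 benzyl 3-bromopropanoate; 2 1-bromoicosane
Product: 4 benzyl tricosanoate, via zinc homoenolate 3 (not isolated)
Conditions: 1 (1.5 equiv), Zn dust (1.6 equiv), I2 (5 mol%), DMA, 70 °C, 3 h; then 2 (1.0 equiv), Pd2(dba)3 (2 mol%), PCyp3 (8 mol%), N-methylimidazole (1.2 equiv), THF/DMA 2:1, 80 °C, 14 h
Reagents that add atoms: zinc dust, [Zn] (its atom sits only in intermediate 3; none of it remains in 4)
Why: Oxidative insertion of zinc into the C–Br bond of 1 gives the ester-chelated zinc homoenolate 3, whose β-carbon is now nucleophilic, and this undergoes a Negishi C(sp3)–C(sp3) cross-coupling with the primary bromide 2 (the electron-rich bulky PCyp3 drives oxidative addition and outpaces β-hydride elimination, N-methylimidazole activates the organozinc), forming C3–C4 with no stereocentre created.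

**Compound list**
1 | benzyl 3-bromopropanoate | BrCCC(=O)OCc1ccccc1 | starting material
2 | 1-bromoicosane | CCCCCCCCCCCCCCCCCCCCBr | starting material
3 | (3-benzyloxy-3-oxopropyl)zinc bromide, the zinc homoenolate of benzyl propanoate | Br[Zn]CCC(=O)OCc1ccccc1 | intermediate
4 | benzyl tricosanoate | CCCCCCCCCCCCCCCCCCCCCCC(=O)OCc1ccccc1 | target

**Total step count:** 1
**Longest linear sequence:** 1 step

**Most likely failures and fallbacks**
The route has a single step, so the three risks are the three stages of step 1.

Risk 1, step 1, zinc insertion into 1: the β-bromo ester may eliminate to benzyl acrylate or dimerise (Wurtz) instead of giving 3. The fallback sets out from 2 and comes back at 4, using an acetal-masked homoenolate instead of the ester one. Compound 2 is coupled with commercial [2-(1,3-dioxan-2-yl)ethyl]magnesium bromide under Li2CuCl4 catalysis (THF, −10 °C to rt) to give 2-docosyl-1,3-dioxane F1. Acetal hydrolysis (2 M HCl, THF, 60 °C) gives tricosanal F2. NHC-catalysed oxidative esterification of F2 with benzyl alcohol (triazolium salt/DBU, 3,3',5,5'-tetra-tert-butyldiphenoquinone, THF, rt) then gives 4.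

Risk 2, step 1, the alkyl–alkyl coupling of 3 with 2: the chelated homoenolate may transmetalate slowly, so that β-hydride elimination to 1-icosene and reduction of 2 take over. The fallback sets out from 3 (made from 1 as in step 1) and comes back at 4, replacing the alkyl electrophile by an acyl one. Compound 3 is acylated with icosanoyl chloride under Pd(PPh3)4 catalysis (THF/toluene, rt) to give benzyl 4-oxotricosanoate F3. Condensation with tosylhydrazine (THF, 50 °C) gives benzyl 4-(2-tosylhydrazinylidene)tricosanoate F4. Reduction of F4 with catecholborane (CHCl3, 0 °C), then NaOAc·3H2O at reflux, removes the ketone oxygen and gives 4 with the ester untouched.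

Risk 3, step 1, survival of the benzyl ester: Pd(0) with an electron-rich phosphine at 80 °C may insert into the benzylic C–O bond, and zinc salts may assist ester cleavage. The fallback sets out from 2 and comes back at 4, installing the benzyl group only after the C–C bond is made. Compound 2 is coupled under the same Pd2(dba)3/PCyp3/N-methylimidazole conditions with commercial (3-ethoxy-3-oxopropyl)zinc bromide to give ethyl tricosanoate F5. Transesterification of F5 with excess benzyl alcohol (Ti(OiPr)4 5 mol%, toluene, reflux, ethanol distilled off) gives 4.

**Further compounds**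
F1 | step 1 | 2-docosyl-1,3-dioxane | CCCCCCCCCCCCCCCCCCCCCCC1OCCCO1
F2 | step 1 | tricosanal | CCCCCCCCCCCCCCCCCCCCCCC=O
F3 | step 1 | benzyl 4-oxotricosanoate | CCCCCCCCCCCCCCCCCCCC(=O)CCC(=O)OCc1ccccc1
F4 | step 1 | benzyl 4-(2-tosylhydrazinylidene)tricosanoate (E/Z mixture) | CCCCCCCCCCCCCCCCCCCC(=NNS(=O)(=O)c1ccc(C)cc1)CCC(=O)OCc1ccccc1
F5 | step 1 | ethyl tricosanoate | CCCCCCCCCCCCCCCCCCCCCCC(=O)OCC
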